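**Plan**

- Cuts, in retrosynthetic order: the ester bond at C3–O; the C7–C11 bond; then, once C6=C7 and C9=C10 are traced back to a C6 ketone and a dithiane-masked C8 ketone (C1=C2 restored), the two ring bonds C3–C4 and C5–C10 together; the open chain is finally cut at C5–C6, O–Si, C1=C2, both C8–S bonds, C6–C7 and C8–C9.
- Forward: the chain is joined linearly from a C9–C10–C1 bromo acetal, acetylide (C7, C8), a carbamoyl chloride (C6), a dithiol on C8, a Wittig unit (C2, C3), the silyl dienol ether and last the C4/C5/C14/C15 butenyl unit. Rings A and B then arise together in step 8, ring B is adjusted to the hydroxyisopropyl dienone, and a separately made thioacrylic acid is attached last.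
- Enabling feature: in ring A the contiguous C3–O, C4–CH3 (C15) and C5–CH3 (C14) are the imprint of a 1-silyloxy diene terminus (C3) adding to an (E)-2-methylbut-2-enoyl alkene (C4=C5). The C6 carbon of ring B is the activating ketone inside the tether, and C8 is a dithiane, so the precursor is achiral.
- Stereochemistry: C4/C5 cis from the (E)-dienophile; C3 trans to both methyls from the (E)-enol ether plus the endo tether carbonyl; absolute configuration from a chiral oxazaborolidinium catalyst. C10, C6 and C8 are transient centres; the side-chain (Z)-geometry comes from an anti-carbomagnesiation.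

Key step: step 8

Locants: all compounds carry the eremophilane numbers of the target (C1–C10 decalin, C14 on C5, C15 on C4, C11–C13 the hydroxyisopropyl unit on C7), also in the open-chain precursors.

Assumption: the (S)-oxazaborolidinium salt is taken to deliver the (3R,4R,5S,10S) adduct; its sense of induction on this α-methyl enone cannot be predicted with confidence, and if the adduct proves to be the antipode the (R)-catalyst is used with no other change.

**Route**

Step 1
Reactants: 1 2-(2-bromoethyl)-1,3-dioxolane; 2 lithium acetylide–ethylenediamine complex (LiC≡CH·H2NCH2CH2NH2)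
Product: 3 2-(but-3-yn-1-yl)-1,3-dioxolane
Conditions: DMSO, 10 °C → rt
Reagents that add atoms: lithium acetylide–ethylenediamine complex, [Li]C#C.NCCN
Why: SN2 alkylation of an acetylide by an unhindered primary bromide in a dipolar aprotic solvent; the acetal is inert to base.

Step 2
Reactants: 3 2-(but-3-yn-1-yl)-1,3-dioxolane; 4 N-methoxy-N-methylcarbamoyl chloride
Product: 6 5-(1,3-dioxolan-2-yl)-N-methoxy-N-methylpent-2-ynamide, via lithium acetylide 5 (not isolated)
Conditions: n-BuLi, THF, −78 °C; then 4, −78 → 0 °C
Reagents that add atoms: N-methoxy-N-methylcarbamoyl chloride, CON(C)C(Cl)=O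
Why: Acylation of a lithium acetylide by a carbamoyl chloride; the N-methoxy-N-methyl amide formed resists a second addition.

Step 3
Reactants: 6 5-(1,3-dioxolan-2-yl)-N-methoxy-N-methylpent-2-ynamide; 7 propane-1,3-dithiol
Product: 9 2-{2-[2-(1,3-dioxolan-2-yl)ethyl]-1,3-dithian-2-yl}-N-methoxy-N-methylacetamide, via vinyl sulfide 8 (not isolated)
Conditions: NaOMe (1.2 equiv), MeOH/CH2Cl2, −10 °C → rt
Reagents that add atoms: propane-1,3-dithiol, SCCCS
Why: Double thia-Michael addition of a 1,3-dithiol to an alkynyl carbonyl compound: the first thiolate adds at the β-carbon C8 and the pendant thiol closes the six-membered dithiane at the same carbon, which masks the C8 ketone and leaves C7 as CH2.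

Step 4
Reactants: 9 dithiane acetal amide; 10 water
Product: 11 N-methoxy-N-methyl-2-[2-(3-oxopropyl)-1,3-dithian-2-yl]acetamide
Conditions: 1 N aq. HCl, THF, rt
Reagents that add atoms: water, O
Why: Acid-catalysed acetal hydrolysis; the dithiane and the N-methoxy-N-methyl amide are stable to dilute aqueous acid.

Step 5
Reactants: 11 aldehyde; 12 (triphenylphosphoranylidene)acetaldehyde
Product: 13 N-methoxy-N-methyl-2-{2-[(3E)-5-oxopent-3-en-1-yl]-1,3-dithian-2-yl}acetamide
Conditions: toluene, 80 °C
Reagents that add atoms: (triphenylphosphoranylidene)acetaldehyde, O=CC=P(c1ccccc1)(c1ccccc1)c1ccccc1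
Why: Wittig olefination with a stabilised ylide, which gives the (E)-enal and adds C2 and C3.

Step 6
Reactants: 13 (E)-enal; 14 triisopropylsilyl trifluoromethanesulfonate
Product: 15 N-methoxy-N-methyl-2-{2-[(2E,4E)-5-(triisopropylsilyloxy)penta-2,4-dien-1-yl]-1,3-dithian-2-yl}acetamide
Conditions: Et3N, Et2O, −78 °C → rt
Reagents that add atoms: triisopropylsilyl trifluoromethanesulfonate, CC(C)[Si](C(C)C)(C(C)C)OS(=O)(=O)C(F)(F)F
Why: Soft enolisation of an enal (O-silylation, then γ-deprotonation at C10) to the silyl dienol ether, expected mainly as the (E,E)-isomer from the s-trans enal; the amide is not enolised under these conditions, which is why C6 is carried as an amide and not yet as the enolisable ketone.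

Step 7
Reactants: 15 silyloxy diene amide; 16 (E)-2-bromobut-2-ene
Product: 18 (3E)-3-methyl-1-{2-[(2E,4E)-5-(triisopropylsilyloxy)penta-2,4-dien-1-yl]-1,3-dithian-2-yl}pent-3-en-2-one, via lithium hemiaminal 17 (not isolated)
Conditions: 16, t-BuLi (2 equiv), Et2O, −78 °C; then 15, THF, −78 °C; aq. NH4Cl
Reagents that add atoms: (E)-2-bromobut-2-ene, C/C=C(\C)Br
Why: Weinreb ketone synthesis: bromine–lithium exchange proceeds with retention of alkene geometry, and the chelated tetrahedral adduct releases the tigloyl ketone only on neutral work-up, which the triisopropylsilyl enol ether should survive.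

Step 8
Reactants: 18 achiral trienone
Product: 19 cis-fused cycloadduct (3R,4R,5S,10S)
Conditions: oxazaborolidinium bis(trifluoromethanesulfonyl)imide (20 mol%), made in situ from (S)-1-(2-methylphenyl)-3,3-diphenyltetrahydro-1H,3H-pyrrolo[1,2-c][1,3,2]oxazaborole and HN(SO2CF3)2, CH2Cl2, −78 → −20 °C
Reagents that add atoms: none
Why: The protonated oxazaborolidine binds the C6 ketone and lowers the LUMO of the (E)-tigloyl alkene C4=C5, to which the (E,E)-silyloxy diene C10=C1–C2=C3 adds in a concerted, asynchronous, suprafacial [4+2] cycloaddition forming C3–C4 and C5–C10; the closest known reaction types are the Lewis-acid-promoted intramolecular Diels–Alder reaction of 1,7,9-decatrien-3-ones to cis-fused octalones and the chiral-oxazaborolidinium-catalysed intramolecular and transannular Diels–Alder reactions of triene aldehydes and ketones. Ring A closes as the six-membered cycloadduct ring and ring B as the six-membered tether ring C5–C6–C7–C8–C9–C10 (type 1 fused mode; the four-atom tether excludes the bridged orientation and the fully substituted C8 favours the folded conformer). C4 and C5 follow from the (E)-geometry of the dienophile, which keeps C15 and C14 cis through the suprafacial addition; C3 follows from the (E)-enol ether and the endo position of the complexed tether carbonyl, which place the silyloxy group trans to both methyls; C10 follows from the same endo transition state (cis fusion, H10 syn to C14) and is erased in step 16. The absolute sense at all four centres comes from the catalyst, whose aryl groups shield one enantiotopic face of the bound enone. The step needs endo over exo selectivity, fused over bridged regiochemistry and one enone face, secured in that order by the compact Lewis-acid complex of the in-tether carbonyl, by the tether length and by the catalyst, while the low temperature suppresses the uncatalysed background reaction and loss of the silyl enol ether.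

Step 9
Reactants: 19 cycloadduct
Product: 20 C6 alcohol (C6 epimers)
Conditions: NaBH4, MeOH/CH2Cl2, 0 °C → rt
Reagents that add atoms: none
Why: Borohydride reduction of the ketone; the new C6 carbinol centre is inconsequential because either epimer is eliminated in step 12.

Step 10
Reactants: 20 C6 alcohol; 10 water
Product: 21 β-hydroxy ketone (C8 ketone, C6 hydroxyl, C1=C2 retained)
Conditions: MeI, CaCO3, MeCN/H2O, 50 °C
Reagents that add atoms: water, O
Why: Alkylative dithiane hydrolysis: S-methylation makes the thioacetal a leaving group and water releases the C8 ketone, the buffered neutral medium sparing the aldol-type hydroxy ketone, the alkene and the silyl ether.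

Step 11
Reactants: 21 β-hydroxy ketone
Product: 22 saturated β-hydroxy ketone
Conditions: H2 (1 atm), 10% palladium on carbon, EtOAc, rt
Reagents that add atoms: none
Why: Heterogeneous hydrogenation of the only alkene (C1=C2), placed here because the sulfur that would poison the catalyst is gone and no conjugated alkene is yet present.

Step 12
Reactants: 22 saturated β-hydroxy ketone
Product: 24 enone (C6=C7 conjugated to the C8 ketone), via C6 mesylate 23 (not isolated)
Conditions: MsCl, Et3N, CH2Cl2, 0 °C; then DBU, rt
Reagents that add atoms: none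
Why: Mesylation followed by E1cB elimination across C6–C7; both C6 epimers converge on the same enone.

Step 13
Reactants: 24 enone; 25 iodine
Product: 26 7-iodo enone
Conditions: pyridine/CH2Cl2, 0 °C → rt
Reagents that add atoms: iodine, II
Why: α-Iodination of a cyclic enone by reversible conjugate addition of pyridine at C6, iodination of the enolate at C7 and elimination, a reaction known for 4,4-disubstituted cyclohexenones.

Step 14
Reactants: 26 7-iodo enone
Product: 27 7-iodo allylic alcohol (C8 epimers)
Conditions: NaBH4, CeCl3·7H2O, MeOH, −40 → 0 °C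
Reagents that add atoms: none
Why: Luche 1,2-reduction removes the carbonyl that would not tolerate the organolithium step; the C8 carbinol centre is inconsequential and is reoxidised in step 16.

Step 15
Reactants: 27 7-iodo allylic alcohol; 28 acetone
Product: 30 allylic diol (C8 hydroxyl and C7 2-hydroxypropan-2-yl), via dilithio species 29 (not isolated)
Conditions: t-BuLi (3.2 equiv), THF, −78 °C; then 28, −78 → 0 °C
Reagents that add atoms: acetone, CC(C)=O
Why: Deprotonation of the hydroxyl and iodine–lithium exchange give a C7 alkenyllithium whose 1,2-addition to acetone forms the C7–C11 bond.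

Step 16
Reactants: 30 allylic diol
Product: 32 (3R,4R,5R)-11-hydroxy-3-(triisopropylsilyloxy)eremophila-6,9-dien-8-one, via hydroxy enone 31 (not isolated)
Conditions: 2-iodoxybenzoic acid (IBX, 4 equiv), DMSO, rt → 75 °C
Reagents that add atoms: none
Why: IBX oxidises the secondary allylic alcohol to the C8 ketone at room temperature and, on heating, dehydrogenates the enone at C9–C10 through its C8–C9 enol (IBX-mediated α,β-dehydrogenation); the tertiary alcohol and the silyl ether are inert.

Step 17
Reactants: 32 silyl-protected dienone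
Product: 33 (3R,4R,5R)-3,11-dihydroxyeremophila-6,9-dien-8-one
Conditions: Bu4NF, THF, rt
Reagents that add atoms: none
Why: Fluoride cleavage of the secondary triisopropylsilyl ether; nothing else in the molecule is fluoride-labile.

Step 18
Reactants: 34 prop-2-yn-1-ol; 35 methylmagnesium bromide; 36 dimethyl disulfide
Product: 38 (Z)-2-methyl-3-(methylsulfanyl)prop-2-en-1-ol, via magnesium chelate 37 (not isolated)
Conditions: 35 (2.5 equiv), CuI (10 mol%), THF, −10 °C → rt; then 36, 0 °C → rt
Reagents that add atoms: methylmagnesium bromide, C[Mg]Br; dimethyl disulfide, CSSC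
Why: Copper-catalysed anti-carbomagnesiation of the propargylic alkoxide gives a five-membered alkenylmagnesium chelate with magnesium on C3 cis to the CH2O group, and sulfenylation of that carbon–magnesium bond by the disulfide with retention sets the (Z)-geometry (sulfur trans to the methyl).

Step 19
Reactants: 38 (Z)-thio allylic alcohol
Product: 39 (Z)-2-methyl-3-(methylsulfanyl)prop-2-enal
Conditions: MnO2, CH2Cl2, rt
Reagents that add atoms: none
Why: Allylic oxidation with MnO2 under neutral conditions, which should leave the sulfide and the alkene geometry untouched.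

Step 20
Reactants: 39 (Z)-thio enal; 40 sodium chlorite
Product: 41 (Z)-2-methyl-3-(methylsulfanyl)prop-2-enoic acid
Conditions: NaH2PO4, 2-methylbut-2-ene (large excess), t-BuOH/H2O, 0 °C → rt
Reagents that add atoms: sodium chlorite, [Na+].[O-]Cl=O
Why: Pinnick oxidation of the aldehyde; the alkene scavenger removes hypochlorous acid before it can oxidise the sulfide.

Step 21
Reactants: 33 diol dienone; 41 (Z)-thioacrylic acid
Product: 42 (3R,4R,5R)-11-hydroxy-8-oxoeremophila-6,9-dien-3-yl (2Z)-2-methyl-3-(methylsulfanyl)prop-2-enoate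
Conditions: N,N'-dicyclohexylcarbodiimide, 4-(dimethylamino)pyridine (cat.), CH2Cl2, 0 °C → rt
Reagents that add atoms: (Z)-2-methyl-3-(methylsulfanyl)prop-2-enoic acid, CS/C=C(/C)C(=O)O
Why: Steglich esterification; only the secondary C3 alcohol is acylated because the tertiary C11 alcohol is too hindered, and the low temperature is chosen to keep the (Z)-thioacrylate from isomerising.

**Compound list**

1 | 2-(2-bromoethyl)-1,3-dioxolane | BrCCC1OCCO1 | starting material
2 | lithium acetylide–ethylenediamine complex | [Li]C#C.NCCN | starting material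
3 | 2-(but-3-yn-1-yl)-1,3-dioxolane | C#CCCC1OCCO1 | intermediate
4 | N-methoxy-N-methylcarbamoyl chloride | CON(C)C(Cl)=O | starting material
5 | [4-(1,3-dioxolan-2-yl)but-1-yn-1-yl]lithium | [Li]C#CCCC1OCCO1 | intermediate (not isolated)
6 | 5-(1,3-dioxolan-2-yl)-N-methoxy-N-methylpent-2-ynamide | CON(C)C(=O)C#CCCC1OCCO1 | intermediate
7 | propane-1,3-dithiol | SCCCS | starting material
8 | 5-(1,3-dioxolan-2-yl)-N-methoxy-N-methyl-3-[(3-sulfanylpropyl)sulfanyl]pent-2-enamide (alkene geometry open) | CON(C)C(=O)C=C(CCC1OCCO1)SCCCS | intermediate (not isolated)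
9 | 2-{2-[2-(1,3-dioxolan-2-yl)ethyl]-1,3-dithian-2-yl}-N-methoxy-N-methylacetamide | CON(C)C(=O)CC1(CCC2OCCO2)SCCCS1 | intermediate
10 | water | O | starting material
11 | N-methoxy-N-methyl-2-[2-(3-oxopropyl)-1,3-dithian-2-yl]acetamide | CON(C)C(=O)CC1(CCC=O)SCCCS1 | intermediate
12 | (triphenylphosphoranylidene)acetaldehyde | O=CC=P(c1ccccc1)(c1ccccc1)c1ccccc1 | starting material
13 | N-methoxy-N-methyl-2-{2-[(3E)-5-oxopent-3-en-1-yl]-1,3-dithian-2-yl}acetamide | CON(C)C(=O)CC1(CC/C=C/C=O)SCCCS1 | intermediate
14 | triisopropylsilyl trifluoromethanesulfonate | CC(C)[Si](C(C)C)(C(C)C)OS(=O)(=O)C(F)(F)F | starting material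
15 | N-methoxy-N-methyl-2-{2-[(2E,4E)-5-(triisopropylsilyloxy)penta-2,4-dien-1-yl]-1,3-dithian-2-yl}acetamide | CON(C)C(=O)CC1(C/C=C/C=C/O[Si](C(C)C)(C(C)C)C(C)C)SCCCS1 | intermediate
16 | (E)-2-bromobut-2-ene (methyl groups cis) | C/C=C(\C)Br | starting material
17 | lithium hemiaminal from 15 and the butenyllithium (tetrahedral adduct at C6) | C/C=C(\C)C(O[Li])(N(C)OC)CC1(C/C=C/C=C/O[Si](C(C)C)(C(C)C)C(C)C)SCCCS1 | intermediate (not isolated)
18 | (3E)-3-methyl-1-{2-[(2E,4E)-5-(triisopropylsilyloxy)penta-2,4-dien-1-yl]-1,3-dithian-2-yl}pent-3-en-2-one (achiral key-step precursor) | C/C=C(\C)C(=O)CC1(C/C=C/C=C/O[Si](C(C)C)(C(C)C)C(C)C)SCCCS1 | intermediate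
19 | cis-fused cycloadduct (3R,4R,5S,10S): C1=C2, C3 silyloxy trans to the cis C4 and C5 methyls, H10 cis to the C5 methyl, C6 ketone, C8 spiro-1,3-dithiane | CC(C)[Si](C(C)C)(C(C)C)O[C@@H]1C=C[C@@H]2CC3(SCCCS3)CC(=O)[C@]2(C)[C@H]1C | intermediate
20 | C6 alcohol of 19 (C6 epimers; C3, C4, C5, C10 as in 19) | CC(C)[Si](C(C)C)(C(C)C)O[C@@H]1C=C[C@@H]2CC3(SCCCS3)CC(O)[C@]2(C)[C@H]1C | intermediate
21 | β-hydroxy ketone: C8 ketone, C6 hydroxyl (epimers), C1=C2 | CC(C)[Si](C(C)C)(C(C)C)O[C@@H]1C=C[C@@H]2CC(=O)CC(O)[C@]2(C)[C@H]1C | intermediate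
22 | saturated β-hydroxy ketone: as 21 with C1–C2 reduced | CC(C)[Si](C(C)C)(C(C)C)O[C@@H]1CC[C@@H]2CC(=O)CC(O)[C@]2(C)[C@H]1C | intermediate
23 | C6 methanesulfonate of 22 | CC(C)[Si](C(C)C)(C(C)C)O[C@@H]1CC[C@@H]2CC(=O)CC(OS(C)(=O)=O)[C@]2(C)[C@H]1C | intermediate (not isolated)
24 | enone: C6=C7 conjugated to the C8 ketone, cis-fused, C3 silyloxy | CC(C)[Si](C(C)C)(C(C)C)O[C@@H]1CC[C@@H]2CC(=O)C=C[C@]2(C)[C@H]1C | intermediate
25 | iodine | II | starting material
26 | 7-iodo enone | CC(C)[Si](C(C)C)(C(C)C)O[C@@H]1CC[C@@H]2CC(=O)C(I)=C[C@]2(C)[C@H]1C | intermediate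
27 | 7-iodo allylic alcohol (C8 epimers) | CC(C)[Si](C(C)C)(C(C)C)O[C@@H]1CC[C@@H]2CC(O)C(I)=C[C@]2(C)[C@H]1C | intermediate
28 | acetone | CC(C)=O | starting material
29 | dilithio species: C8 lithium alkoxide, C7 alkenyllithium | CC(C)[Si](C(C)C)(C(C)C)O[C@@H]1CC[C@@H]2CC(O[Li])C([Li])=C[C@]2(C)[C@H]1C | intermediate (not isolated)
30 | allylic diol: C6=C7, C8 hydroxyl (epimers), C7 2-hydroxypropan-2-yl | CC(C)[Si](C(C)C)(C(C)C)O[C@@H]1CC[C@@H]2CC(O)C(C(C)(C)O)=C[C@]2(C)[C@H]1C | intermediate
31 | hydroxy enone: C6=C7, C8 ketone, C11 hydroxyl, C9–C10 saturated | CC(C)[Si](C(C)C)(C(C)C)O[C@@H]1CC[C@@H]2CC(=O)C(C(C)(C)O)=C[C@]2(C)[C@H]1C | intermediate (not isolated)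
32 | (3R,4R,5R)-11-hydroxy-3-(triisopropylsilyloxy)eremophila-6,9-dien-8-one | CC(C)[Si](C(C)C)(C(C)C)O[C@@H]1CCC2=CC(=O)C(C(C)(C)O)=C[C@]2(C)[C@H]1C | intermediate
33 | (3R,4R,5R)-3,11-dihydroxyeremophila-6,9-dien-8-one | O[C@@H]1CCC2=CC(=O)C(C(C)(C)O)=C[C@]2(C)[C@H]1C | intermediate
34 | prop-2-yn-1-ol | C#CCO | starting material
35 | methylmagnesium bromide | C[Mg]Br | starting material
36 | dimethyl disulfide | CSSC | starting material
37 | 4-methyl-2,5-dihydro-1,2-oxamagnesole (cyclic alkenylmagnesium alkoxide) | CC1=C[Mg]OC1 | intermediate (not isolated)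
38 | (Z)-2-methyl-3-(methylsulfanyl)prop-2-en-1-ol | CS/C=C(/C)CO | intermediate
39 | (Z)-2-methyl-3-(methylsulfanyl)prop-2-enal | CS/C=C(/C)C=O | intermediate
40 | sodium chlorite | [Na+].[O-]Cl=O | starting material
41 | (Z)-2-methyl-3-(methylsulfanyl)prop-2-enoic acid | CS/C=C(/C)C(=O)O | intermediate
42 | (3R,4R,5R)-11-hydroxy-8-oxoeremophila-6,9-dien-3-yl (2Z)-2-methyl-3-(methylsulfanyl)prop-2-enoate | CS/C=C(/C)C(=O)O[C@@H]1CCC2=CC(=O)C(C(C)(C)O)=C[C@]2(C)[C@H]1C | target

**Step count and risks**

Total steps: 21. Longest linear sequence: 18 (steps 1–17 and 21); steps 18–20 make the side-chain acid.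

Most likely to fail, in this order:

Step 8. The bulky chiral Lewis acid may activate the trisubstituted α-methyl enone too weakly, facial or endo selectivity may erode, or the acid may strip the silyl enol ether before cyclisation; in addition the silyloxy terminus bonds to the enone β-carbon only because the tether dictates it, so the diene oxygen gives less rate help than in a free pairing. The fallback gives up asymmetric catalysis: starting from 18, the cyclisation is promoted with Me2AlCl (1.1 equiv, CH2Cl2, −78 → 0 °C), an ordinary Lewis-acid intramolecular Diels–Alder reaction, to give the racemic cis-fused adduct F1. Its enantiomers are separated by preparative chromatography on a chiral stationary phase (cellulose tris(3,5-dimethylphenylcarbamate)), and the (3R,4R,5S,10S) enantiomer rejoins the route as 19.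

Step 16. The oxidation may stop at the enone stage because enolisation towards C9 next to the ring-fusion carbon is slow, or prolonged heating may degrade the tertiary carbinol. The fallback separates the two events and replaces the IBX dehydrogenation by a Saegusa–Ito oxidation. Starting from 30, MnO2 in CH2Cl2 gives the hydroxy enone 31, now isolated. LiHMDS (2.2 equiv) and TMSCl in THF at −78 °C then give the bis(trimethylsilyl) dienol ether F2, and Pd(OAc)2 (1.1 equiv) in MeCN at rt introduces C9=C10 to give the C11 trimethylsilyl ether F3. K2CO3 in MeOH removes the tertiary silyl group and returns 32.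

Step 21. Acyl transfer to the hindered C3 hydroxyl from a poorly electrophilic push–pull acid may be slow enough for reversible conjugate addition of the pyridine catalyst to scramble the (Z)-geometry. The fallback forms the carbon–sulfur bond after the ester bond. From 34 and 35 the same anti-carbomagnesiation, quenched with I2, gives (Z)-3-iodo-2-methylprop-2-en-1-ol F4; MnO2 gives (Z)-3-iodo-2-methylprop-2-enal F5 and NaClO2 oxidation gives (Z)-3-iodo-2-methylprop-2-enoic acid F6. The alcohol 33 is acylated with this configurationally robust acid (N,N'-dicyclohexylcarbodiimide, 4-(dimethylamino)pyridine) to the iodo ester F7. A stereoretentive palladium-catalysed coupling with Bu3SnSMe (Pd(PPh3)4, toluene, 90 °C), which involves no free thiolate that could add to the dienone, then gives 42.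

Further compounds
F1 | step 8 | racemic cis-fused adduct (19 together with its mirror image) | CC(C)[Si](C(C)C)(C(C)C)O[C@@H]1C=C[C@@H]2CC3(SCCCS3)CC(=O)[C@]2(C)[C@H]1C.CC(C)[Si](C(C)C)(C(C)C)O[C@H]1C=C[C@H]2CC3(SCCCS3)CC(=O)[C@@]2(C)[C@@H]1C
F2 | step 16 | bis(trimethylsilyl) dienol ether: C6=C7, C8(OSiMe3)=C9, C11 trimethylsilyl ether | CC(C)[Si](C(C)C)(C(C)C)O[C@@H]1CC[C@@H]2C=C(O[Si](C)(C)C)C(C(C)(C)O[Si](C)(C)C)=C[C@]2(C)[C@H]1C
F3 | step 16 | C11 trimethylsilyl ether of 32 | CC(C)[Si](C(C)C)(C(C)C)O[C@@H]1CCC2=CC(=O)C(C(C)(C)O[Si](C)(C)C)=C[C@]2(C)[C@H]1C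
F4 | step 21 | (Z)-3-iodo-2-methylprop-2-en-1-ol | I/C=C(/C)CO
F5 | step 21 | (Z)-3-iodo-2-methylprop-2-enal | I/C=C(/C)C=O
F6 | step 21 | (Z)-3-iodo-2-methylprop-2-enoic acid | I/C=C(/C)C(=O)O
F7 | step 21 | (3R,4R,5R)-11-hydroxy-8-oxoeremophila-6,9-dien-3-yl (2Z)-3-iodo-2-methylprop-2-enoate | I/C=C(/C)C(=O)O[C@@H]1CCC2=CC(=O)C(C(C)(C)O)=C[C@]2(C)[C@H]1C
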